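(Its constants are assumed; the run is a simulation.)

Hours are the unit I count in here, for flasks that differ in temperature and each run for 20 h.

    starting material + reagent → intermediate + by-product (k1 = 0.45 M⁻¹ h⁻¹, Ea1 = 71.0 kJ mol⁻¹)
    2 starting material → self-condensation product (k2 = 0.50 M⁻¹ h⁻¹, Ea2 = 64.0 kJ mol⁻¹)
    target + by-product → side product (k3 = 0.088 M⁻¹ h⁻¹, Ea3 = 65.0 kJ mol⁻¹)
    intermediate → target (k4 = 0.12 h⁻¹, Ea4 = 97.0 kJ mol⁻¹)
    reagent ⇌ dormant form (K5 = 0.52, k5 = 0.72 h⁻¹, Ea5 = 83.0 kJ mol⁻¹, ΔH5 = −60.0 kJ mol⁻¹)
    (constants at 25 °C)

all flasks: starting material 0.50 M; reagent 2.50 M; time 20 h
- summer: temperature 10 °C
- noon: temperature −5 °C
- autumn: temperature 25 °C
- spring: temperature −20 °C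

- the flask that comes out highest in amount of target, in percent of the starting material charged, or "all alike" when all lie within 1.5 percentage points (summer / noon / autumn / spring / all alike)
- target at the end, in percent of the starting material charged, summer
- target at the end, in percent of the starting material charged, noon
- target at the end, in percent of the starting material charged, autumn
- target at the end, in percent of the starting material charged, spring

- in percentages every species weighs as the starting material in it: one self-condensation product counts as two
- a doubled species enters its step squared and goes two at a time
- at 25 °C the constants are as listed, elsewhere as the activation energies and enthalpies make them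

Turn the question round: what would the numbers have to say for a colder flask to beat autumn? Target comes from intermediate by a first-order step, so I carry the clock number n, the rate constant of that step at the flask's temperature times the time of the run, which counts the intermediate lifetimes that fit in the run; in autumn it is 2.40.

I solve both ends and join them. If the whole charge became intermediate at once, the part turned into target would be one minus exp(−n), which is close to n when n is small. If intermediate is made steadily through the run, that part is nearer 0.5 n. So for small n, with intermediate made at a steady or falling pace and no target lost, the target's share of target plus intermediate lies between these two.

The step speeds up by a factor of 1000 from spring to autumn; reckoned from its activation energy, spring's clock number is 0.002288, and summer's is 0.302. Counting the whole charge, the ceilings on target are 90.9% in autumn, 26.1% in summer and 0.229% in spring.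

I look at two ways a colder flask could win. It could send more starting material to intermediate, but the starting ratio of use by the reagent step to use by self-condensation, a selectivity factor, is 1.4 in spring, less than 2.25 in autumn. Or autumn could lose target in the step with by-product, by more than the ratio of its ceiling to summer's, 3.48. But by-product, one for each starting material used by the reagent step, cannot pass 0.50 M, so that loss is at most a factor of 2.41, which is smaller. I commit to autumn, and I estimate target there between 26.1% and 63.0%: the upper figure is the autumn ceiling times the share that the starting ratio gives the reagent step, and the lower one divides that by the full loss factor.

The forecast also says autumn, with 14.5% in summer, 0.86% at noon, 45% in autumn and 0.015% in spring, resting on “The slow, high-barrier conversion of intermediate to target sets the outcome”. Its autumn figure lies inside my range.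

Autumn comes out highest, with 49.1% of target, more than 13.9% in summer, 0.818% at noon and 0.0144% in spring. In autumn at 20.0 h, the side product already stands at 21.4%. Spring at that time holds 0.0144% of target beside 12.0% of intermediate, a share of 0.120% against a clock number of 0.00229. Spring left to 200 h has a clock number of 0.0229 and holds 0.778% of target beside 51.7% of intermediate, a share of 1.48%, between 1.14% and 2.29%.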